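**Assumption:** the target is the (1R,8E) isomer exactly as drawn (the [C@H] centre is R by CIP); 8-chloro-1-octyne and methyl 4-bromo-3,5-dimethoxybenzoate are treated as catalogue items. The route has not been run; conditions are proposed from known reaction classes.

## Retrosynthetic overview

1. The (R)-carbinol comes last, by asymmetric transfer hydrogenation of the fully deprotected macrocyclic aryl ketone; the ring-B phenols are unmasked with BBr3 just before, while C1 is still a ketone.
2. The 22-membered ring is closed at the diaryl ether: an intramolecular Cu-mediated O-arylation in which a C2v-symmetric 5-alkylresorcinol, unmasked in situ, is desymmetrised on the 4-bromo-3,5-dimethoxyaryl ketone (key step).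
3. The seco-ketone comes from a long-chain alkyl Grignard and methyl 4-bromo-3,5-dimethoxybenzoate (C1–C2 bond).
4. The E-alkene (C8=C9) comes from hydrozirconation of 8-chloro-1-octyne and sp2–sp3 Negishi coupling with an aryl-pentyl bromide.
5. Ring A comes from 1-bromo-3,5-dimethoxybenzene (OMe to OSiEt3 swap, then Cu-catalysed Grignard alkylation). Both benzene rings are bought; the macrocycle is the only ring formed.

## Route

**Step 1**
Reactants: 1, 1-bromo-3,5-dimethoxybenzene
Product: 2, 1-bromo-3,5-bis(triethylsilyloxy)benzene
Conditions: Et3SiH (2.5 equiv), B(C6F5)3 (5 mol %), CH2Cl2, rt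
Reagents that add atoms: triethylsilane, CC[SiH](CC)CC
Why: Piers–Rubinsztajn-type B(C6F5)3/hydrosilane cleavage of aryl methyl ethers gives the aryl silyl ethers directly with loss of methane and leaves Ar–Br untouched; this makes ring A removable by fluoride later without touching ring B.

**Step 2**
Reactants: 2, 1-bromo-3,5-bis(triethylsilyloxy)benzene; 3, 1,5-dibromopentane
Product: 4, 1-(5-bromopentyl)-3,5-bis(triethylsilyloxy)benzene
Conditions: Mg, THF, 40 °C; then add to 3 (4 equiv), Li2CuCl4 (3 mol %), THF, −10 °C → rt
Reagents that add atoms: none other than reactant 3 (BrCCCCCBr)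
Why: Kochi-type Cu-catalysed coupling of an aryl Grignard with a primary alkyl bromide; excess dibromide suppresses double arylation, and aryl silyl ethers tolerate Grignard formation.

**Step 3**
Reactants: 5, 8-chloro-1-octyne; 4, 1-(5-bromopentyl)-3,5-bis(triethylsilyloxy)benzene
Product: 6, 1-[(6E)-13-chlorotridec-6-en-1-yl]-3,5-bis(triethylsilyloxy)benzene
Conditions: 5, Cp2Zr(H)Cl (1.3 equiv), THF, rt; then 4, Pd(acac)2 (2.5 mol %), LiBr, THF/NMP, 55 °C
Reagents that add atoms: none other than reactant 5 (ClCCCCCCC#C)
Why: Schwartz hydrozirconation is syn with Zr on the terminal carbon, so only the E-alkenyl metal forms; ligand-free Negishi-type sp2–sp3 coupling with the primary bromide retains geometry (sets 8E), and the alkyl chloride and silyl ethers should be inert (the main risk is Cl/Br exchange with LiBr).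

**Step 4**
Reactants: 6, the E-alkenyl chloride; 7, methyl 4-bromo-3,5-dimethoxybenzoate
Product: 8, (8E)-1-(4-bromo-3,5-dimethoxyphenyl)-14-[3,5-bis(triethylsilyloxy)phenyl]tetradec-8-en-1-one
Conditions: 7, MeNH(OMe)·HCl (1.55 equiv), i-PrMgCl (3.0 equiv), THF, −20 °C; then RMgCl from 6 (Mg, cat. BrCH2CH2Br, THF, reflux), −20 → 0 °C; aq. NH4Cl
Reagents that add atoms: none other than reactant 7 (COC(=O)c1cc(OC)c(Br)c(OC)c1); the amine salt and i-PrMgCl leave no atoms
Why: Weinreb ketone synthesis with the amide generated in situ from the ester; the chelated tetrahedral intermediate stops at the ketone, and a primary alkyl Grignard does not exchange with the aryl bromide at or below 0 °C. The alkene is too remote (7-exo) for radical cyclisation during Mg insertion.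

**Step 5 (key step)**
Reactants: 8, the bis-silylated seco-ketone
Product: 9, the 22-membered macrocyclic diaryl ether ketone (8E): ring-A oxygen bonded to C-4 of ring B, ring B 3,5-di-OMe, ring A 5-OH free
Conditions: CuI (1.0 equiv), picolinic acid (2.0 equiv), K3PO4 (4 equiv), CsF (2.5 equiv), DMSO, 90 °C, syringe-pump addition to 2 mM, Ar
Reagents that add atoms: none
Why: fluoride removes both TES groups to give the symmetric resorcinolate, and an intramolecular Ullmann-type O-arylation (Cu/picolinic acid, conditions developed for hindered diaryl ethers) then closes the ring. Either of the two equivalent phenoxides gives the same product, so no O-differentiation is needed and bis-arylation cannot occur within one molecule. The para-acyl group activates the di-ortho-methoxy C–Br, and high dilution suppresses oligomers. The hindered bromide has no close precedent in a macrocyclisation and is the main risk.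

**Step 6**
Reactants: 9, the macrocyclic dimethyl ether ketone
Product: 10, the macrocyclic triphenol ketone (C1-oxo analogue of the target)
Conditions: BBr3 (6 equiv), CH2Cl2, −78 → 0 °C; MeOH quench
Reagents that add atoms: none
Why: BBr3 Lewis-acid demethylation, done while C1 is still a ketone so no ionisable benzylic alcohol is exposed; the diaryl ether and the isolated E-alkene are expected to survive at or below 0 °C.

**Step 7**
Reactants: 10, the macrocyclic triphenol ketone
Product: 11, target, (1R,8E)
Conditions: RuCl[(R,R)-TsDPEN](p-cymene) (2 mol %), HCO2H/Et3N (5:2), DMF, 40 °C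
Reagents that add atoms: none (H only)
Why: Noyori–Ikariya asymmetric transfer hydrogenation of an aryl n-alkyl ketone; the (R,R)-catalyst delivers hydride in the same sense as acetophenone → (R)-1-phenylethanol, giving the (R)-carbinol. Free phenols and the isolated alkene are not touched, and no later step can erode the centre.

## Compound list

1 | 1-bromo-3,5-dimethoxybenzene | COc1cc(Br)cc(OC)c1 | starting material
2 | 1-bromo-3,5-bis(triethylsilyloxy)benzene | CC[Si](CC)(CC)Oc1cc(Br)cc(O[Si](CC)(CC)CC)c1 | intermediate
3 | 1,5-dibromopentane | BrCCCCCBr | starting material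
4 | 1-(5-bromopentyl)-3,5-bis(triethylsilyloxy)benzene | CC[Si](CC)(CC)Oc1cc(CCCCCBr)cc(O[Si](CC)(CC)CC)c1 | intermediate
5 | 8-chloro-1-octyne | ClCCCCCCC#C | starting material
6 | 1-[(6E)-13-chlorotridec-6-en-1-yl]-3,5-bis(triethylsilyloxy)benzene | CC[Si](CC)(CC)Oc1cc(CCCCC/C=C/CCCCCCCl)cc(O[Si](CC)(CC)CC)c1 | intermediate
7 | methyl 4-bromo-3,5-dimethoxybenzoate | COC(=O)c1cc(OC)c(Br)c(OC)c1 | starting material
8 | (8E)-1-(4-bromo-3,5-dimethoxyphenyl)-14-[3,5-bis(triethylsilyloxy)phenyl]tetradec-8-en-1-one | CC[Si](CC)(CC)Oc1cc(CCCCC/C=C/CCCCCCC(=O)c2cc(OC)c(Br)c(OC)c2)cc(O[Si](CC)(CC)CC)c1 | intermediate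
9 | 22-membered macrocyclic diaryl ether ketone, ring B di-O-methyl, 8E | Oc1cc2cc(c1)Oc1c(OC)cc(cc1OC)C(=O)CCCCCC/C=C/CCCCC2 | intermediate
10 | macrocyclic triphenol ketone (1-oxo analogue of the target), 8E | Oc1cc2cc(c1)Oc1c(O)cc(cc1O)C(=O)CCCCCC/C=C/CCCCC2 | intermediate
11 | target, (1R,8E) | Oc1cc2cc(c1)Oc1c(O)cc(cc1O)[C@H](O)CCCCCC/C=C/CCCCC2 | target

## Summary

Total steps: 7. Longest linear sequence: 7 (from 1; compounds 3, 5 and 7 are purchased and enter directly).

Steps most likely to fail, each with a fallback that changes the approach:

- **Step 5 (macro-etherification on the di-ortho-methoxy bromide).** Fallback: move the ring closure away from the C–O bond. Form the diaryl ether intermolecularly on small fragments (4-bromo-3,5-dimethoxybenzaldehyde plus a mono-protected 5-alkynylresorcinol), then close the 22-membered ring at C8–C9 by ring-closing alkyne metathesis and trans-selective semi-reduction.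
- **Step 3 (alkenylzirconium / alkyl bromide coupling).** Fallback: build C8–C9 as an alkyne instead. Alkylate the lithium acetylide of 5 with bromide 4 (n-BuLi, THF/DMPU), then convert the internal alkyne to the E-alkene by Ru-catalysed trans-hydrosilylation and protodesilylation.
- **Step 4 (one-pot ester → ketone with the long-chain Grignard).** Fallback: add the Grignard from 6 to 4-bromo-3,5-dimethoxybenzaldehyde and oxidise the resulting carbinol to 8 with Dess–Martin periodinane, a two-step addition/oxidation replacing the acyl substitution.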